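**Retrosynthetic overview**

1. The C7 octanoate is installed last by acylation of the (R)-tertiary alcohol; the C7 stereocentre comes from an enzymatic hydroxylative dearomatisation of the carbocycle, which stays aromatic until then.
2. The pyran ring (C1, O2, C3, C4, C4a, C8a) is disconnected across C1–C8a and O2–C3 and made in one flask from 2-methyl-5-(non-1-yn-1-yl)resorcinol and Cl2CHOMe by formylation/6-endo cycloisomerisation to a 2-benzopyrylium salt.
3. Enabling feature: O2–C1H is a formyl group in enol-ether guise, C8a is the ring carbon ortho to the C8 oxygen and para to the C6 oxygen (the nucleophilic site of a resorcinol), and C3=C4 with its heptyl chain is an alkyne in disguise; in the aromatic precursor the carbons that become C8a and C5 are symmetry-equivalent, so only one formylation product is possible.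
4. The alkynyl resorcinol comes from Sonogashira coupling of 5-bromo-2-methylresorcinol with non-1-yne; the bromide comes from 2,6-dimethoxytoluene by iridium-catalysed C–H borylation/bromination and demethylation.
5. Ring order: benzene ring purchased; pyran ring formed second (step 4); carbocycle dearomatised third (step 5).

Key step: step 4

Remark: locants are those of the isochromene ring (C1, O2, C3, C4, C4a, C5, C6, C7, C8, C8a); the monooxygenase of step 5 is assumed to be available as a lysate from heterologous expression in E. coli and is a catalyst, not a starting material.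

**Route**

Step 1
Reactants: 1 1,3-dimethoxy-2-methylbenzene (2,6-dimethoxytoluene)
Product: 3 5-bromo-1,3-dimethoxy-2-methylbenzene, via aryl pinacol boronate 2 (not isolated)
Conditions: [Ir(OMe)(cod)]2 (1.5 mol%), dtbpy (3 mol%), B2pin2 (1.0 equiv), cyclohexane, 80 °C; then CuBr2 (3.5 equiv), MeOH/H2O (1:1), 80 °C
Reagents that add atoms: bis(pinacolato)diboron B2pin2, CC1(C)OB(OC1(C)C)B1OC(C)(C)C(C)(C)O1 (boryl group of 2); CuBr2, Br[Cu]Br (bromine of 3)
Why: Iridium-catalysed C–H borylation is sterically controlled and should occur only at the one ring C–H with no ortho substituent (para to the methyl group), and copper-mediated bromodeboronation of the crude boronate then places bromine on that carbon.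

Step 2
Reactants: 3 5-bromo-1,3-dimethoxy-2-methylbenzene
Product: 4 5-bromo-2-methylbenzene-1,3-diol
Conditions: BBr3 (3 equiv), CH2Cl2, −78 °C to rt; then H2O
Reagents that add atoms: none
Why: BBr3 cleavage of aryl methyl ethers is reliable on a substrate whose only other function is an aryl bromide.

Step 3
Reactants: 4 5-bromo-2-methylbenzene-1,3-diol; 5 non-1-yne
Product: 6 2-methyl-5-(non-1-yn-1-yl)benzene-1,3-diol
Conditions: PdCl2(PPh3)2 (5 mol%), CuI (5 mol%), Et3N/DMF (1:2), degassed, 80 °C
Reagents that add atoms: none
Why: Sonogashira coupling should proceed because the bromide is meta to both hydroxyl groups, so it is not deactivated by phenoxide resonance, and free phenols are tolerated by the palladium/copper system.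

Step 4
Reactants: 6 2-methyl-5-(non-1-yn-1-yl)benzene-1,3-diol
Product: 9 3-heptyl-6,8-dihydroxy-7-methylisochromenylium triflate (2-benzopyrylium salt), via chloro ether 7 (not isolated), via alkynyl benzaldehyde 8 (not isolated)
Conditions: Cl2CHOMe (1.2 equiv), AgOTf (1.2 equiv), CH2Cl2, −78 to 0 °C; then Au(OAc)3 (5 mol%), 0 °C to rt; Et2O/hexane trituration
Reagents that add atoms: dichloromethyl methyl ether, COC(Cl)Cl (C1 and O2); silver triflate AgOTf, [Ag+].[O-]S(=O)(=O)C(F)(F)F (triflate counter-ion)
Why: Proposed new method: AgOTf abstracts chloride from Cl2CHOMe to give the chloro(methoxy)methylium ion, which attacks the ring carbon ortho to one hydroxyl and para to the other (Rieche-type formylation, C1–C8a bond) to give chloro ether 7 and one equivalent of TfOH, and 7 loses chloromethane to unveil aldehyde 8 in the flask. The formyl oxygen of 8 then adds to the alkyne activated by the gold catalyst and the acid, and protodeauration by the TfOH formed in the first stage gives the aromatic 2-benzopyrylium triflate (O2–C3 bond). The closest known reaction types are the AgOTf-promoted Rieche formylation of electron-rich arenes and the gold triacetate/Brønsted acid cycloisomerisation of 6-alkynyl-2,4-dihydroxybenzaldehydes to 2-benzopyrylium salts, merged here without isolation of the aldehyde. The pyran ring closes by 6-endo-dig attack of the carbonyl oxygen on the distal alkyne carbon, preferred over 5-exo-dig because it gives an aromatic pyrylium and because that carbon is the conjugate position of the ortho-formyl group. No stereocentre is formed. The step needs site selectivity in the formylation, secured by the symmetry of 6 (its only two unsubstituted ring positions are equivalent), and chemoselectivity for the arene over the alkyne, secured by the much higher nucleophilicity of the resorcinol ring at low temperature; the gold salt is added only after formylation so that the electron-rich resorcinol cannot reduce it.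

Step 5
Reactants: 9 3-heptyl-6,8-dihydroxy-7-methylisochromenylium triflate
Product: 12 (7R)-3-heptyl-7-hydroxy-7-methyl-6H-isochromene-6,8(7H)-dione, via keto aldehyde 10 (not isolated), via hydroxylated dienone 11 (not isolated)
Conditions: K2HPO4/KH2PO4 buffer (50 mM, pH 8.0)/DMSO (19:1), 30 °C, 30 min; then a flavin-dependent monooxygenase (the one from a panel that gives the 7R alcohol, clarified E. coli lysate), NADP+ (cat.), glucose 6-phosphate (2 equiv), glucose-6-phosphate dehydrogenase, air, 30 °C
Reagents that add atoms: dioxygen (air), O=O (one oxygen atom, the C7 hydroxyl); water, O (added at C1 in 10 and 11, released again on ring closure to 12)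
Why: At pH 8 the pyrylium ion should add water at C1 and the lactol open to keto aldehyde 10, a 2,4-dihydroxy-3-methyl-6-(2-oxoalkyl)benzaldehyde of the kind such monooxygenases hydroxylate at the methyl-bearing ring carbon (enzymatic hydroxylative phenol dearomatisation), with the pocket of the chosen enzyme delivering the flavin hydroperoxide oxygen to one face so that the C7 carbinol is formed as (R), after which 11 should reclose spontaneously by hemiacetalisation and vinylogous dehydration to the pyran.

Step 6
Reactants: 12 (7R)-3-heptyl-7-hydroxy-7-methyl-6H-isochromene-6,8(7H)-dione; 13 octanoyl chloride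
Product: 14 (7R)-3-heptyl-7-methyl-6,8-dioxo-7,8-dihydro-6H-isochromen-7-yl octanoate (target)
Conditions: octanoyl chloride (1.5 equiv), iPr2NEt (2 equiv), DMAP (0.2 equiv), CH2Cl2, 0 °C to rt
Reagents that add atoms: none
Why: DMAP-catalysed acyl transfer should esterify the hindered tertiary α-ketol while only tertiary amines touch the amine-sensitive pyran, and since no bond at C7 is broken the (R) configuration is retained.

**Compound list**

1 | 1,3-dimethoxy-2-methylbenzene (2,6-dimethoxytoluene) | COc1cccc(OC)c1C | starting material
2 | 2-(3,5-dimethoxy-4-methylphenyl)-4,4,5,5-tetramethyl-1,3,2-dioxaborolane (aryl pinacol boronate, not isolated) | COc1cc(B2OC(C)(C)C(C)(C)O2)cc(OC)c1C | intermediate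
3 | 5-bromo-1,3-dimethoxy-2-methylbenzene | COc1cc(Br)cc(OC)c1C | intermediate
4 | 5-bromo-2-methylbenzene-1,3-diol | Cc1c(O)cc(Br)cc1O | intermediate
5 | non-1-yne | CCCCCCCC#C | starting material
6 | 2-methyl-5-(non-1-yn-1-yl)benzene-1,3-diol | CCCCCCCC#Cc1cc(O)c(C)c(O)c1 | intermediate
7 | 4-[chloro(methoxy)methyl]-2-methyl-5-(non-1-yn-1-yl)benzene-1,3-diol (chloro ether, not isolated) | CCCCCCCC#Cc1cc(O)c(C)c(O)c1C(Cl)OC | intermediate
8 | 2,4-dihydroxy-3-methyl-6-(non-1-yn-1-yl)benzaldehyde (not isolated) | CCCCCCCC#Cc1cc(O)c(C)c(O)c1C=O | intermediate
9 | 3-heptyl-6,8-dihydroxy-7-methylisochromenylium trifluoromethanesulfonate | CCCCCCCc1cc2cc(O)c(C)c(O)c2c[o+]1.[O-]S(=O)(=O)C(F)(F)F | intermediate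
10 | 2,4-dihydroxy-3-methyl-6-(2-oxononyl)benzaldehyde (keto aldehyde, not isolated) | CCCCCCCC(=O)Cc1cc(O)c(C)c(O)c1C=O | intermediate
11 | (5R)-4,5-dihydroxy-5-methyl-6-oxo-2-(2-oxononyl)cyclohexa-1,3-diene-1-carbaldehyde (hydroxylated dienone, not isolated) | CCCCCCCC(=O)CC1=C(C=O)C(=O)[C@](C)(O)C(O)=C1 | intermediate
12 | (7R)-3-heptyl-7-hydroxy-7-methyl-6H-isochromene-6,8(7H)-dione | O[C@]1(C)C(=O)C=C2C=C(CCCCCCC)OC=C2C1=O | intermediate
13 | octanoyl chloride | CCCCCCCC(Cl)=O | starting material
14 | (7R)-3-heptyl-7-methyl-6,8-dioxo-7,8-dihydro-6H-isochromen-7-yl octanoate | CCCCCCCC(=O)O[C@]1(C)C(=O)C=C2C=C(CCCCCCC)OC=C2C1=O | target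

**Step count and risks**

Total step count: 6. Longest linear sequence: 6 steps (from 1 to 14); 5 and 13 are purchased.

Steps most likely to fail:

1. Step 4 (proposed new method). The free phenolic oxygens may intercept the carbenium ion (O-formylation). Loss of chloromethane from the strongly stabilised oxocarbenium stage may stall. Triflic acid may add across the alkyne before the carbonyl oxygen is free to attack, and the pyrylium carbon C1 may be trapped by unreacted arene. The fallback uses known chemistry, sets out from 6 and comes back at 9. Vilsmeier–Haack formylation (POCl3, DMF, MeCN, 0 °C to rt) should give the aryl-methylidene dimethyliminium chloride F1, which is hydrolysed with water at 50 °C to aldehyde 8, now isolated. Gold-catalysed cycloisomerisation (Au(OAc)3, 5 mol%, TfOH, 1.1 equiv, 1,2-dichloroethane, rt) should then close the pyrylium ring to give 9.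

2. Step 5. Hydrolytic ring opening of the pyrylium may be incomplete at pH 8 (persistence of the quinoidal anhydrobase). The enzyme may turn over the heptyl ketone slowly, or the open keto aldehyde may undergo intramolecular aldol condensation while waiting. The fallback sets out from 6 and comes back at 12. Aldehyde 8 is prepared and isolated by the Vilsmeier–Haack sequence described above. Copper-mediated enantioselective oxidative dearomatisation ([Cu(MeCN)4]PF6, (−)-sparteine, O2, iPr2NEt, DMAP, CH2Cl2, −78 to −10 °C) should give the (R)-configured vinylogous acid F2; (−)-sparteine is the ligand expected to lead to the (R) series. CuI-catalysed 6-endo cycloisomerisation in buffered MeCN at rt should then give 12.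

3. Step 3. The bis-phenoxide may bind and slow the palladium catalyst, so that oxidative dimerisation of the alkyne outruns the slow oxidative addition. The fallback sets out from 4 and comes back at 6. Silylation (TBSCl, imidazole, DMF, rt) should give 5-bromo-1,3-bis[(tert-butyldimethylsilyl)oxy]-2-methylbenzene F3. Sonogashira coupling with 5 (PdCl2(PPh3)2, CuI, Et3N, 70 °C) should give 1,3-bis[(tert-butyldimethylsilyl)oxy]-2-methyl-5-(non-1-yn-1-yl)benzene F4. Desilylation with TBAF in THF at 0 °C should then give 6.

**Further compounds**

F1 | step 4 | [2,4-dihydroxy-3-methyl-6-(non-1-yn-1-yl)phenyl]methylidene-dimethylammonium chloride | CCCCCCCC#Cc1cc(O)c(C)c(O)c1C=[N+](C)C.[Cl-]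
F2 | step 5 | (5R)-4,5-dihydroxy-5-methyl-2-(non-1-yn-1-yl)-6-oxocyclohexa-1,3-diene-1-carbaldehyde | CCCCCCCC#CC1=C(C=O)C(=O)[C@](C)(O)C(O)=C1
F3 | step 3 | 5-bromo-1,3-bis[(tert-butyldimethylsilyl)oxy]-2-methylbenzene | Cc1c(O[Si](C)(C)C(C)(C)C)cc(Br)cc1O[Si](C)(C)C(C)(C)C
F4 | step 3 | 1,3-bis[(tert-butyldimethylsilyl)oxy]-2-methyl-5-(non-1-yn-1-yl)benzene | CCCCCCCC#Cc1cc(O[Si](C)(C)C(C)(C)C)c(C)c(O[Si](C)(C)C(C)(C)C)c1
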